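**Assumption:** the target is taken exactly as the given SMILES, i.e. an all-trans (2R,3S,4R)-oxolane with an (S)-configured benzylic carbinol; LiNCy2 and the CBS catalyst are used as pre-formed commercial reagents.

**Retrosynthetic overview**
1. Target ⇐ keto-aldehyde 18 by one reduction (CHO → CH2OH, ArC=O → (S)-carbinol). In 18 both C-3 and C-4 are epimerisable and all-trans is the thermodynamic isomer, so only C-2 has to be set absolutely.
2. 18 ⇐ 4-aroyl-3-vinyl-oxolane 16 by C=C cleavage.
3. 16 ⇐ vinyl oxirane 10 + aryl vinyl ketone 15 by Pd(0)-catalysed ring expansion of the oxirane to the oxolane (forms O1–C5 and C3–C4).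
4. 10 ⇐ 3,4,5-trimethoxybenzaldehyde 6 + allyl chloride (asymmetric chloroallylboration sets C-2); 15 ⇐ veratrole + 3-chloropropanoyl chloride.
5. Arenes from p-cresol and catechol. Ring order: oxirane (step 3), then oxolane (step 6).

**Route**

Step 1
Reactants: 1 p-cresol
Product: 4 3,5-dibromo-4-hydroxybenzaldehyde, via 2,6-dibromo-4-methylphenol 2 (not isolated), via 2,6-dibromo-4-(dibromomethyl)phenol 3 (not isolated)
Conditions: Br2 (2.05 equiv), o-dichlorobenzene, 35 °C; Br2 (2.1 equiv), 150–160 °C; H2O, 100 °C (one pot)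
Reagents that add atoms: bromine, BrBr; water, O
Why: Electrophilic aromatic bromination ortho to OH, then radical benzylic dibromination and hydrolysis of the benzal bromide (established one-pot oxidation of p-cresol).

Step 2
Reactants: 4 3,5-dibromo-4-hydroxybenzaldehyde
Product: 6 3,4,5-trimethoxybenzaldehyde, via sodium 4-formyl-2,6-dimethoxyphenolate 5 (not isolated)
Conditions: NaOMe (4 equiv), CuCl (10 mol%), DMF–MeOH, 115 °C; then Me2SO4, 60 °C (same pot)
Reagents that add atoms: sodium methoxide, C[O-].[Na+]; dimethyl sulfate, COS(=O)(=O)OC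
Why: Cu(I)-catalysed Ullmann-type methoxylation of both aryl bromides, then Williamson O-methylation of the phenolate.

Step 3
Reactants: 6 3,4,5-trimethoxybenzaldehyde; 7 allyl chloride
Product: 10 (2S,3R)-2-(3,4,5-trimethoxyphenyl)-3-vinyloxirane (cis), via (Z)-γ-chloroallyl-diisopinocampheylborane 8 (not isolated), via (1S,2S)-2-chloro-1-(3,4,5-trimethoxyphenyl)but-3-en-1-ol 9 (not isolated)
Conditions: 7, LiNCy2, (+)-Ipc2BOMe [from (−)-α-pinene], Et2O/THF, −95 °C; BF3·OEt2; 6, −95 °C, 4 h; ethanolamine, rt; crude 9, DBU, CH2Cl2, rt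
Reagents that add atoms: none
Why: Brown–Oehlschlager asymmetric γ-chloroallylboration (chair Zimmerman–Traxler transition state; Re-face delivery by the (+)-Ipc2B reagent sets the carbinol centre as 1S and gives the syn-chlorohydrin), then SN2 ring closure to the cis-vinyl oxirane with the carbinol centre untouched.

Step 4
Reactants: 11 catechol
Product: 12 veratrole (1,2-dimethoxybenzene)
Conditions: MeI (2.5 equiv), K2CO3, acetone, reflux
Reagents that add atoms: iodomethane, CI
Why: Double Williamson etherification of the catechol.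

Step 5
Reactants: 12 veratrole; 13 3-chloropropanoyl chloride
Product: 15 1-(3,4-dimethoxyphenyl)prop-2-en-1-one, via 3-chloro-1-(3,4-dimethoxyphenyl)propan-1-one 14 (not isolated)
Conditions: AlCl3 (1.2 equiv), CH2Cl2, 0 °C; aqueous work-up; crude 14, Et3N, CH2Cl2, rt (use 15 fresh, BHT-stabilised)
Reagents that add atoms: none
Why: Friedel–Crafts acylation para to a methoxy group, then E1cB dehydrochlorination of the β-chloro ketone.

Step 6
Reactants: 10 (2S,3R)-2-(3,4,5-trimethoxyphenyl)-3-vinyloxirane; 15 1-(3,4-dimethoxyphenyl)prop-2-en-1-one (1.5 equiv)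
Product: 16 (3,4-dimethoxyphenyl)[(3R,4R,5R)-4-ethenyl-5-(3,4,5-trimethoxyphenyl)oxolan-3-yl]methanone (all-trans)
Conditions: Pd2(dba)3·CHCl3 (2.5 mol%), dppe (6 mol%), THF, 0 °C → rt; then DBU (5 mol%), rt
Reagents that add atoms: none
Why: Proposed new method: Pd(0) ionises the allylic C–O bond of 10 to a zwitterionic π-allyl-Pd alkoxide, the alkoxide adds to enone 15 (oxa-Michael) and the resulting ketone enolate closes on the proximal allyl terminus (5-exo Tsuji–Trost), so the oxirane is expanded by the two enone carbons in a stepwise ionic sequence. The C-2 carbinol centre is never a reacting centre and is carried over unchanged; π–σ–π face exchange lets C-3 settle trans to the aryl group, and C-4 (α to C=O) equilibrates to trans. The closest known reaction type is the Pd-catalysed ring expansion of vinyl oxiranes with heterocumulenes and with doubly activated alkenes; a mono-activated aryl vinyl ketone with a 2-aryl-3-vinyloxirane and transfer of the carbinol configuration has not, to my knowledge, been shown.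

Step 7
Reactants: 16 the 4-ethenyl-oxolanyl ketone
Product: 18 (2R,3R,4R)-4-(3,4-dimethoxybenzoyl)-2-(3,4,5-trimethoxyphenyl)oxolane-3-carbaldehyde, via 1,2-diol 17 (not isolated)
Conditions: OsO4 (2 mol%), NaIO4 (4 equiv), 2,6-lutidine (2 equiv), dioxane–H2O 3:1, rt
Reagents that add atoms: osmium tetroxide (catalytic oxygen donor), O=[Os](=O)(=O)=O; sodium periodate (terminal oxidant), [Na+].[O-]I(=O)(=O)=O
Why: Lemieux–Johnson dihydroxylation/glycol cleavage of the terminal alkene; C-3 (α to CHO) and C-4 (α to C=O) are both epimerisable and all-trans is the thermodynamic isomer, so any 2,3-cis material from step 6 can converge here.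

Step 8
Reactants: 18 the keto-aldehyde
Product: 20 (S)-(3,4-dimethoxyphenyl)[(3R,4S,5R)-4-(hydroxymethyl)-5-(3,4,5-trimethoxyphenyl)oxolan-3-yl]methanol (target), via (3,4-dimethoxyphenyl)[(3R,4S,5R)-4-(hydroxymethyl)-5-(3,4,5-trimethoxyphenyl)oxolan-3-yl]methanone 19 (not isolated)
Conditions: Me-CBS (0.3 equiv; the enantiomer that gives 20), BH3·SMe2 (2.5 equiv), THF, −30 → 0 °C; MeOH quench
Reagents that add atoms: none
Why: Borane reduces the aldehyde first, then the Corey–Bakshi–Shibata reduction of the aryl ketone gives the (S)-carbinol under catalyst control (aryl as the large group), reinforced by the Felkin–Anh preference of the C-4 centre (C-3 branch anti to hydride).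

**Compound list**
1 | p-cresol (4-methylphenol) | Cc1ccc(O)cc1 | starting material
2 | 2,6-dibromo-4-methylphenol | Cc1cc(Br)c(O)c(Br)c1 | intermediate (not isolated)
3 | 2,6-dibromo-4-(dibromomethyl)phenol | BrC(Br)c1cc(Br)c(O)c(Br)c1 | intermediate (not isolated)
4 | 3,5-dibromo-4-hydroxybenzaldehyde | O=Cc1cc(Br)c(O)c(Br)c1 | intermediate
5 | sodium 4-formyl-2,6-dimethoxyphenolate | COc1cc(C=O)cc(OC)c1[O-].[Na+] | intermediate (not isolated)
6 | 3,4,5-trimethoxybenzaldehyde | COc1cc(C=O)cc(OC)c1OC | intermediate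
7 | allyl chloride (3-chloroprop-1-ene) | C=CCCl | starting material
8 | (Z)-γ-chloroallyl-diisopinocampheylborane (Ipc from (−)-α-pinene) | Cl/C=C\CB([C@H]1C[C@H]2C[C@H](C2(C)C)[C@@H]1C)[C@H]1C[C@H]2C[C@H](C2(C)C)[C@@H]1C | intermediate (not isolated)
9 | (1S,2S)-2-chloro-1-(3,4,5-trimethoxyphenyl)but-3-en-1-ol (syn) | C=C[C@H](Cl)[C@@H](O)c1cc(OC)c(OC)c(OC)c1 | intermediate (not isolated)
10 | (2S,3R)-2-(3,4,5-trimethoxyphenyl)-3-vinyloxirane (cis) | C=C[C@H]1O[C@H]1c2cc(OC)c(OC)c(OC)c2 | intermediate
11 | catechol | Oc1ccccc1O | starting material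
12 | veratrole | COc1ccccc1OC | intermediate
13 | 3-chloropropanoyl chloride | O=C(Cl)CCCl | starting material
14 | 3-chloro-1-(3,4-dimethoxyphenyl)propan-1-one | COc1ccc(C(=O)CCCl)cc1OC | intermediate (not isolated)
15 | 1-(3,4-dimethoxyphenyl)prop-2-en-1-one | COc1ccc(C(=O)C=C)cc1OC | intermediate
16 | (3,4-dimethoxyphenyl)[(3R,4R,5R)-4-ethenyl-5-(3,4,5-trimethoxyphenyl)oxolan-3-yl]methanone | COc1ccc(C(=O)[C@H]2CO[C@@H](c3cc(OC)c(OC)c(OC)c3)[C@@H]2C=C)cc1OC | intermediate
17 | (3,4-dimethoxyphenyl)[4-(1,2-dihydroxyethyl)-5-(3,4,5-trimethoxyphenyl)oxolan-3-yl]methanone, ring centres as in 16, new carbinol centre as epimer mixture | COc1ccc(C(=O)[C@H]2CO[C@@H](c3cc(OC)c(OC)c(OC)c3)[C@@H]2C(O)CO)cc1OC | intermediate (not isolated)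
18 | (2R,3R,4R)-4-(3,4-dimethoxybenzoyl)-2-(3,4,5-trimethoxyphenyl)oxolane-3-carbaldehyde | COc1ccc(C(=O)[C@H]2CO[C@@H](c3cc(OC)c(OC)c(OC)c3)[C@@H]2C=O)cc1OC | intermediate
19 | (3,4-dimethoxyphenyl)[(3R,4S,5R)-4-(hydroxymethyl)-5-(3,4,5-trimethoxyphenyl)oxolan-3-yl]methanone | COc1ccc(C(=O)[C@H]2CO[C@@H](c3cc(OC)c(OC)c(OC)c3)[C@@H]2CO)cc1OC | intermediate (not isolated)
20 | (S)-(3,4-dimethoxyphenyl)[(3R,4S,5R)-4-(hydroxymethyl)-5-(3,4,5-trimethoxyphenyl)oxolan-3-yl]methanol | COc1ccc([C@@H](O)[C@H]2CO[C@@H](c3cc(OC)c(OC)c(OC)c3)[C@@H]2CO)cc1OC | target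

**Totals:** 8 steps; longest linear sequence 6 steps (1 → 2 → 3 → 6 → 7 → 8).

**Three steps most likely to fail**

Step 3 (chloroallylboration of an electron-rich aldehyde at −95 °C and an acid-sensitive benzylic vinyl oxirane). Fallback, setting out from 6: Wittig olefination with allyltriphenylphosphonium bromide/KOtBu and I2-catalysed isomerisation gives (E)-5-(buta-1,3-dien-1-yl)-1,2,3-trimethoxybenzene F1. Shi epoxidation of the styrenyl double bond with the ent-Shi (L-fructose-derived) ketone and Oxone at pH 10.5 gives (2S,3S)-2-(3,4,5-trimethoxyphenyl)-3-vinyloxirane F2 (trans isomer). F2 enters step 6 in place of 10, because it gives the same π-allyl zwitterion, and the route is rejoined at 16.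

Step 6 (the proposed new step; risks are Pd-catalysed isomerisation of 10 to a dienol/enone before trapping, and oligomerisation of 15). Fallback with known reactions, setting out from 6: step 3 is stopped after the ethanolamine work-up and chlorohydrin 9 is isolated. PMe3-catalysed oxa-Michael addition of 9 to 15 gives 3-{[(1S,2S)-2-chloro-1-(3,4,5-trimethoxyphenyl)but-3-en-1-yl]oxy}-1-(3,4-dimethoxyphenyl)propan-1-one F3. Pd(PPh3)4/Cs2CO3 in THF then effects an intramolecular Tsuji–Trost alkylation of the ketone enolate on the allylic chloride (5-exo), which closes the oxolane and returns to the route at 16.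

Step 7 (18 is a γ-keto aldehyde with two epimerisable centres; base could also open the ring by β-elimination at C-2/C-3 and erode the C-2 configuration). Fallback, setting out from 16: CBS reduction with Me-CBS of the appropriate handedness and catecholborane in toluene at −78 °C (no alkene hydroboration) gives (S)-(3,4-dimethoxyphenyl)[(3R,4R,5R)-4-ethenyl-5-(3,4,5-trimethoxyphenyl)oxolan-3-yl]methanol F4. One-pot OsO4/NaIO4 cleavage followed by NaBH4 in the same flask, so that the aldehyde is never isolated, gives 20 directly.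

**Further compounds**
F1 | step 3 | (E)-5-(buta-1,3-dien-1-yl)-1,2,3-trimethoxybenzene | C=C/C=C/c1cc(OC)c(OC)c(OC)c1
F2 | step 3 | (2S,3S)-2-(3,4,5-trimethoxyphenyl)-3-vinyloxirane (trans) | C=C[C@@H]1O[C@H]1c2cc(OC)c(OC)c(OC)c2
F3 | step 6 | 3-{[(1S,2S)-2-chloro-1-(3,4,5-trimethoxyphenyl)but-3-en-1-yl]oxy}-1-(3,4-dimethoxyphenyl)propan-1-one | C=C[C@H](Cl)[C@@H](OCCC(=O)c1ccc(OC)c(OC)c1)c2cc(OC)c(OC)c(OC)c2
F4 | step 7 | (S)-(3,4-dimethoxyphenyl)[(3R,4R,5R)-4-ethenyl-5-(3,4,5-trimethoxyphenyl)oxolan-3-yl]methanol | COc1ccc([C@@H](O)[C@H]2CO[C@@H](c3cc(OC)c(OC)c(OC)c3)[C@@H]2C=C)cc1OC
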